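All runs were computed with constants of no real substance; noise was put on by code.

1. A small charge started my reckoning: the second substrate stands only 0.0300 M above the starting material. Making target uses one second substrate per starting material. The excess, x, is 30.0% of the starting material charged, and it can carry that much target on to over-reaction product. I call what remains the pool, W, the whole charge less x, the part of the charge left for target plus isomer of the product: 70.0%.

| flask | starting material | second substrate | free enzyme | temperature | remark | time |
|---|---|---|---|---|---|---|
| ochre | 0.10 M | 0.13 M | 10 µM | 37 °C | the very flask that is asked about, followed so far |  |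
| blue | 0.10 M | 0.13 M | 10 µM | 22 °C | run made earlier |  |
| flask | 0.10 M | 0.130 M | 10 µM | 37 °C |  | 2.5 h |

| ochre: time / min | ochre: target / % | blue: time / min | blue: target / % |
|---|---|---|---|
| 10.0 | 57 | 20.0 | 78 |
| 30.0 | 53 | 60.0 | 60 |
| 50.0 | 51 | 120 | 49 |
| 80.0 | 48 | 180 | 48 |
| 120 | 47 | 240 | 46 |
| 150 | 46 | 300 | 44 |

(standard deviation of a reading: 1.5 percentage points)

- Thursday's: at 2.5 h add second substrate, 50.0% of the amount charged, then wait 5.0 h
- Wednesday's: at 2.5 h take out 90% of the target then present, then wait 5.0 h
- Monday's: change nothing and wait 5.0 h more
- Tuesday's: at 2.5 h add free enzyme, 50.0% of the amount charged, then wait 5.0 h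

- removed target is counted in
- the numbers in the tables scatter by 1.5 percentage points (one standard deviation)
- on the list of suspects stand: free enzyme -> unfolded enzyme; starting material + free enzyme <-> starting complex; second substrate + starting complex <-> ternary complex; ternary complex -> free enzyme + target; second substrate + target -> over-reaction product; target + free enzyme <-> isomer of the product + free enzyme
- additions bring no volume worth counting

- target, in percent of the starting material first charged, at 2.5 h
- which option adds most target ("none" when 2 percentage points or less is all one gets) (Thursday's / Wednesday's / Monday's / Tuesday's / none)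
- target present, with what was taken out counted in, in percent of the starting material first charged, after Wednesday's
- target present, with what was taken out counted in, in percent of the starting material first charged, after Tuesday's

2. My first estimate was that target equals W. But the ochre run, this flask followed so far, reads 46% at 150 min, less than W by 24 percentage points. I put that gap in the isomer of the product, and read the share of the pool held as target, f, as 0.657.

3. My objection was that this might be a stall rather than a balance. The blue run, at 22 °C, reads 44% at 300 min, which gives f = 0.629. Within the scatter of 1.5 points I could not tell the two splits apart, so I took it as thermodynamic control and committed to about 46% now.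

4. Monday's and Tuesday's leave W and f as they stand, so I kept about 46%. Thursday's raises the excess by 65.0% of the charge and cuts W to 5.00%.

5. Wednesday's removes 41.4%, which leaves 28.6% in the pool. Splitting that by f gives 60.2% counted, a gain of 14 points. My objection was that the split needs working enzyme. But the wait of 5.0 h is longer than the 50.0 min after which the ochre run stood 5 points above its last reading, so I kept the estimate.

6. The forecast says 46% now, Wednesday's as best, 60% after Wednesday's and 44.5% after Tuesday's. Its Wednesday figure rests on other grounds than mine: “Allowing for enzyme decay, I expect about 60”.

7. The flask gives 46.8%, Wednesday's as best with a gain of 13 points, 59.7% after Wednesday's and 46.7% after Tuesday's.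

    free enzyme → unfolded enzyme (k = 0.00130 min⁻¹, Ea = 223 kJ mol⁻¹)
    starting material + free enzyme ⇌ starting complex (K = 3.70 M⁻¹, k = 2.30 × 10⁵ M⁻¹ min⁻¹, Ea = 38.0 kJ mol⁻¹, ΔH = −30.0 kJ mol⁻¹)
    second substrate + starting complex ⇌ ternary complex (K = 27.0 M⁻¹, k = 12000 M⁻¹ s⁻¹, Ea = 36.0 kJ mol⁻¹, ΔH = −90.0 kJ mol⁻¹)
    ternary complex → free enzyme + target (k = 3900 min⁻¹, Ea = 75.0 kJ mol⁻¹)
    second substrate + target → over-reaction product (k = 0.420 M⁻¹ min⁻¹, Ea = 55.0 kJ mol⁻¹)
    target + free enzyme ⇌ isomer of the product + free enzyme, rate k6*[free enzyme]*[target] forward; the back reaction follows from the equilibrium constant (K = 0.440, k = 3500 M⁻¹ min⁻¹, Ea = 54.0 kJ mol⁻¹, ΔH = −18.0 kJ mol⁻¹)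
    (constants at 37 °C)

At 150 min this flask holds target 46.8% and isomer of the product 20.7%, together 67.5% against the pool of 70.0%, with starting material at 1.51% and over-reaction product at 31.0% against the excess of 30.0%. A run of this flask without the falling back of isomer of the product to target holds 0.968% target instead of 46.8%, so that way back holds up the target by 46 points. The forecast would be wrong for a flask charged otherwise: at 0.140 M of second substrate, or at 0.0926 M of starting material, other charges held, the answer to "now" has moved by 5 points.

In the neighbour flask charged with 0.22 M of second substrate, x is 120%, so W is −20.0%, below zero, and I expect little target. That neighbour holds 7.44% target and 88.8% over-reaction product at 150 min.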